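The chromanone ring (O1–C2–C3–C4(=O)–C4a–C8a) fused to the phloroglucinol-derived ring A is traced to an α-aryloxy α'-diazo ketone made from L-lactate, in which the carbonyl carbon (future C4) is bonded to C2, not to C3. Photochemical Wolff rearrangement shifts C2, with retention, onto the diazo carbon (C2–C3 bond) and leaves a ketene at C4 that acylates the adjacent electron-rich ring carbon C4a (C4–C4a bond), closing the pyranone in one operation; kinetic protonation then sets the cis-2,3-dimethyl pattern. The benzylic centre comes from asymmetric copper hydride reduction of a 4-phenylcoumarin; C8 is then alkylated with (S)-lavandulyl iodide and quaternised by palladium-catalysed asymmetric dearomative prenylation.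

Key step: step 5

Remark: ring positions of the target are numbered as in chromene (O1, C2, C3, C4, C4a, C5 to C8, C8a); the target is a cyclic vinylogous acid written as one enol tautomer of an interconverting set.

Step 1
Reactants: 1 5,7-dihydroxy-4-phenylcoumarin; 2 tert-butyl (S)-lactate
Product: 3 tert-butyl (2R)-2-[(5-hydroxy-2-oxo-4-phenyl-2H-chromen-7-yl)oxy]propanoate
Conditions: PPh3, DIAD, THF, 0 °C to rt
Reagents that add atoms: none
Why: Mitsunobu etherification, in which the 7-OH (the more acidic phenol, vinylogously conjugated to the lactone carbonyl, and unhindered, whereas the 5-OH is shielded by the 4-phenyl ring) should react selectively, and SN2 inversion of the (S)-carbinol sets the (R)-aryloxy carbon that becomes C2.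

Step 2
Reactants: 3 tert-butyl (2R)-2-[(5-hydroxy-2-oxo-4-phenyl-2H-chromen-7-yl)oxy]propanoate
Product: 4 tert-butyl (2R)-2-{[(4R)-5-hydroxy-2-oxo-4-phenyl-3,4-dihydro-2H-chromen-7-yl]oxy}propanoate
Conditions: Cu(OAc)2·H2O (5 mol %), (R)-DTBM-SEGPHOS (5 mol %), (EtO)2MeSiH (2.5 equiv), t-BuOH, toluene, 0 °C to rt; aq. NH4F
Reagents that add atoms: none
Why: Copper hydride-catalysed asymmetric conjugate reduction of a 4-arylcoumarin, in which the bisphosphine-bound copper hydride should add to one face of C4 (the ligand antipode being chosen so that the 4R lactone results) and the enolate is protonated by t-BuOH, while the isolated tert-butyl ester is no conjugate acceptor and should survive.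

Step 3
Reactants: 4 tert-butyl (2R)-2-{[(4R)-5-hydroxy-2-oxo-4-phenyl-3,4-dihydro-2H-chromen-7-yl]oxy}propanoate
Product: 5 tert-butyl (2R)-2-{[(4R)-2-oxo-4-phenyl-5-(triisopropylsilyloxy)-3,4-dihydro-2H-chromen-7-yl]oxy}propanoate
Conditions: i-Pr3SiOTf, 2,6-lutidine, CH2Cl2, 0 °C
Reagents that add atoms: triisopropylsilyl trifluoromethanesulfonate CC(C)[Si](C(C)C)(C(C)C)OS(=O)(=O)C(F)(F)F
Why: Silylation of the remaining phenol under weakly basic conditions, which masks the OH against diazoethane and the ketene of steps 4 and 5 and places a bulky group next to one of the two ring carbons ortho to the ether oxygen.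

Step 4
Reactants: 5 tert-butyl (2R)-2-{[(4R)-2-oxo-4-phenyl-5-(triisopropylsilyloxy)-3,4-dihydro-2H-chromen-7-yl]oxy}propanoate
Product: 7 (4R)-7-{[(2R)-4-diazo-3-oxopentan-2-yl]oxy}-4-phenyl-5-(triisopropylsilyloxy)-3,4-dihydro-2H-chromen-2-one, via acid chloride 6 (not isolated)
Conditions: SOCl2, H2O (1 equiv), CH2Cl2, rt; evaporate; then CH3CHN2 (3 equiv, from N-ethyl-N-nitrosourea, aq. KOH, Et2O), Et2O, −20 °C
Reagents that add atoms: diazoethane CC=[N+]=[N-]
Why: Thionyl chloride converts tert-butyl esters directly into acid chlorides (HCl-promoted loss of the tert-butyl group, then chlorination) and C-acylation of diazoethane gives the α-methyl diazo ketone (first stage of an Arndt–Eistert sequence), excess diazoethane scavenging HCl so that the α-aryloxy stereocentre never meets a base.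

Step 5
Reactants: 7 (4R)-7-{[(2R)-4-diazo-3-oxopentan-2-yl]oxy}-4-phenyl-5-(triisopropylsilyloxy)-3,4-dihydro-2H-chromen-2-one
Product: 10 (4R,8R,9S)-8,9-dimethyl-4-phenyl-5-(triisopropylsilyloxy)-3,4,8,9-tetrahydro-2H,10H-pyrano[2,3-f]chromene-2,10-dione, via ketene 8 (not isolated), via aluminium enolate 9 (not isolated)
Conditions: hν (365 nm LED), CH2Cl2 (0.005 M), −78 °C; then EtAlCl2 (1.5 equiv), −78 °C; then AcOH in THF, −78 °C
Reagents that add atoms: none
Why: Direct irradiation expels N2 from 7 and the aryloxy-bearing carbon migrates with retention from the carbonyl carbon to the diazo carbon (Wolff rearrangement, as in the first half of an Arndt–Eistert homologation), which forms the C2–C3 bond and leaves ketene 8 whose sp carbon is the future C4. EtAlCl2 then activates the ketene and the ring-A carbon ortho to the tethered ether oxygen (future C4a) attacks it, a Lewis acid-promoted Friedel–Crafts acylation of an arene by a ketene that forms the C4–C4a bond; the proton lost on rearomatisation is consumed by the Al–Et bond, leaving the dichloroaluminium enolate 9. The pyranone ring closes in a six-membered mode at the sp carbon, 6-endo-dig with respect to the ketene C=C bond (6-exo with respect to its C=O). C2 is not new, its R configuration coming from L-lactate (inverted in step 1) and being carried through the stereoretentive 1,2-shift; the new centre C3 is set when 9 is protonated at −78 °C on the face anti to the pseudo-axial C2 methyl group, which should give the kinetic cis-2,3-dimethyl (3S) ketone. The step needs rearrangement to outrun carbene 1,2-hydride shift (direct photolysis at low temperature, no metal), intramolecular C-acylation to outrun ketene dimerisation or O-acylation (high dilution, no free OH, no alkene yet in the molecule) and attack at the ring carbon next to the lactone oxygen, not at the one shielded by the bulky silyl ether; the other regioisomer would in any case converge on the same ring-opened compound 18 in step 10.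

Step 6
Reactants: 11 (4S)-4-benzyl-1,3-oxazolidin-2-one; 12 3-methylbut-2-enoyl chloride
Product: 13 (4S)-4-benzyl-3-(3-methylbut-2-enoyl)-1,3-oxazolidin-2-one
Conditions: n-BuLi, THF, −78 °C; then 12, −78 to 0 °C
Reagents that add atoms: none
Why: N-acylation of the lithiated oxazolidinone auxiliary by the acid chloride.

Step 7
Reactants: 13 (4S)-4-benzyl-3-(3-methylbut-2-enoyl)-1,3-oxazolidin-2-one; 14 prenyl bromide
Product: 15 (4S)-4-benzyl-3-[(2S)-5-methyl-2-(prop-1-en-2-yl)hex-4-enoyl]-1,3-oxazolidin-2-one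
Conditions: NaN(SiMe3)2, THF, −78 °C; then 14, −78 to −40 °C
Reagents that add atoms: none
Why: Auxiliary-controlled deconjugative α-alkylation, in which γ-deprotonation gives the chelated (Z)-dienolate and prenyl bromide approaches anti to the 4-benzyl group, setting the (2S) centre that becomes the lavandulyl stereocentre.

Step 8
Reactants: 15 (4S)-4-benzyl-3-[(2S)-5-methyl-2-(prop-1-en-2-yl)hex-4-enoyl]-1,3-oxazolidin-2-one
Product: 16 (2S)-5-methyl-2-(prop-1-en-2-yl)hex-4-en-1-ol, (S)-lavandulol
Conditions: LiBH4, MeOH (1 equiv), Et2O, 0 °C; aq. NaOH work-up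
Reagents that add atoms: none
Why: Reductive cleavage of the imide to the primary alcohol with release of the auxiliary, under conditions that do not enolise the β,γ-unsaturated stereocentre.

Step 9
Reactants: 16 (2S)-5-methyl-2-(prop-1-en-2-yl)hex-4-en-1-ol
Product: 17 (3S)-3-(iodomethyl)-2,6-dimethylhepta-1,5-diene, (S)-lavandulyl iodide
Conditions: PPh3, I2, imidazole, CH2Cl2, 0 °C to rt
Reagents that add atoms: iodine II
Why: Appel-type iodination at the primary carbinol carbon, which leaves the adjacent stereocentre untouched.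

Step 10
Reactants: 10 (4R,8R,9S)-8,9-dimethyl-4-phenyl-5-(triisopropylsilyloxy)-3,4,8,9-tetrahydro-2H,10H-pyrano[2,3-f]chromene-2,10-dione; 17 (S)-lavandulyl iodide
Product: 19 methyl (3R)-3-{(2R,3S)-5,7-dihydroxy-2,3-dimethyl-8-[(2R)-5-methyl-2-(prop-1-en-2-yl)hex-4-en-1-yl]-4-oxo-3,4-dihydro-2H-chromen-6-yl}-3-phenylpropanoate, via ring-opened methyl ester 18 (not isolated)
Conditions: NaOMe (2.1 equiv), MeOH, 0 °C to rt; then 17 (1.5 equiv), 45 °C; aq. HCl to pH 5, 0 °C
Reagents that add atoms: sodium methoxide [Na+].[O-]C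
Why: Methoxide cleaves the aryl silyl ether (its aryloxide is para to the ketone) and opens the aryl lactone to the bis-phenoxide of 18, whose only unsubstituted ring carbon C8 is then C-alkylated by the primary iodide in the protic medium (C-alkylation of a phloroglucinol-type phenoxide, as in known dearomative lavandulylations of acylphloroglucinols), while the ring-A polyanion should keep the C4 ketone from enolising so that the cis C2/C3 centres hold.

Step 11
Reactants: 19 methyl (3R)-3-{(2R,3S)-5,7-dihydroxy-2,3-dimethyl-8-[(2R)-5-methyl-2-(prop-1-en-2-yl)hex-4-en-1-yl]-4-oxo-3,4-dihydro-2H-chromen-6-yl}-3-phenylpropanoate; 20 prenyl acetate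
Product: 21 methyl (3R)-3-{(2R,3S,8S)-5-hydroxy-2,3-dimethyl-8-(3-methylbut-2-en-1-yl)-8-[(2R)-5-methyl-2-(prop-1-en-2-yl)hex-4-en-1-yl]-4,7-dioxo-3,4,7,8-tetrahydro-2H-chromen-6-yl}-3-phenylpropanoate
Conditions: Pd2(dba)3·CHCl3 (2.5 mol %), trans-N,N'-bis(2-diphenylphosphinobenzoyl)-1,2-diaminocyclohexane (7.5 mol %), Et3N (1.2 equiv), CH2Cl2, 0 °C to rt
Reagents that add atoms: none
Why: Tsuji–Trost-type asymmetric allylic dearomatisation, in which the phenoxide of the acidic 7-OH attacks the unsubstituted terminus of the π-prenyl complex of palladium through C8 (less hindered than C6, which carries the branched benzylic chain), reversible O-allylation funnels to the C-allylated vinylogous acid, and the chiral diphosphine differentiates the two faces of C8 (the ligand antipode being chosen to give 8S).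

Step 12
Reactants: 21 methyl (3R)-3-{(2R,3S,8S)-5-hydroxy-2,3-dimethyl-8-(3-methylbut-2-en-1-yl)-8-[(2R)-5-methyl-2-(prop-1-en-2-yl)hex-4-en-1-yl]-4,7-dioxo-3,4,7,8-tetrahydro-2H-chromen-6-yl}-3-phenylpropanoate
Product: 22 (3R)-3-{(2R,3S,8S)-5-hydroxy-2,3-dimethyl-8-(3-methylbut-2-en-1-yl)-8-[(2R)-5-methyl-2-(prop-1-en-2-yl)hex-4-en-1-yl]-4,7-dioxo-3,4,7,8-tetrahydro-2H-chromen-6-yl}-3-phenylpropanoic acid
Conditions: LiOH·H2O (3 equiv), THF/H2O, 0 °C to rt; then 1 M HCl to pH 3, 0 °C
Reagents that add atoms: lithium hydroxide [Li+].[OH-]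
Why: Saponification of the methyl ester at low temperature, during which ring A is present as its vinylogous-acid anion so that neither C3 enolisation nor retro-Michael loss of the side chain should compete; no stereocentre is formed.

Compound list
1 | 5,7-dihydroxy-4-phenyl-2H-chromen-2-one (5,7-dihydroxy-4-phenylcoumarin) | O=c1cc(-c2ccccc2)c2c(O)cc(O)cc2o1 | starting material
2 | tert-butyl (2S)-2-hydroxypropanoate (tert-butyl L-lactate) | C[C@H](O)C(=O)OC(C)(C)C | starting material
3 | tert-butyl (2R)-2-[(5-hydroxy-2-oxo-4-phenyl-2H-chromen-7-yl)oxy]propanoate | O=c1cc(-c2ccccc2)c2c(O)cc(O[C@H](C)C(=O)OC(C)(C)C)cc2o1 | intermediate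
4 | tert-butyl (2R)-2-{[(4R)-5-hydroxy-2-oxo-4-phenyl-3,4-dihydro-2H-chromen-7-yl]oxy}propanoate | O=C1C[C@H](c2ccccc2)c2c(O)cc(O[C@H](C)C(=O)OC(C)(C)C)cc2O1 | intermediate
5 | tert-butyl (2R)-2-{[(4R)-2-oxo-4-phenyl-5-(triisopropylsilyloxy)-3,4-dihydro-2H-chromen-7-yl]oxy}propanoate | O=C1C[C@H](c2ccccc2)c2c(O[Si](C(C)C)(C(C)C)C(C)C)cc(O[C@H](C)C(=O)OC(C)(C)C)cc2O1 | intermediate
6 | (2R)-2-{[(4R)-2-oxo-4-phenyl-5-(triisopropylsilyloxy)-3,4-dihydro-2H-chromen-7-yl]oxy}propanoyl chloride (not isolated) | O=C1C[C@H](c2ccccc2)c2c(O[Si](C(C)C)(C(C)C)C(C)C)cc(O[C@H](C)C(Cl)=O)cc2O1 | intermediate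
7 | (4R)-7-{[(2R)-4-diazo-3-oxopentan-2-yl]oxy}-4-phenyl-5-(triisopropylsilyloxy)-3,4-dihydro-2H-chromen-2-one | O=C1C[C@H](c2ccccc2)c2c(O[Si](C(C)C)(C(C)C)C(C)C)cc(O[C@H](C)C(=O)C(C)=[N+]=[N-])cc2O1 | intermediate
8 | (4R)-7-{[(2R)-3-methyl-4-oxobut-3-en-2-yl]oxy}-4-phenyl-5-(triisopropylsilyloxy)-3,4-dihydro-2H-chromen-2-one, the ketene (not isolated) | O=C1C[C@H](c2ccccc2)c2c(O[Si](C(C)C)(C(C)C)C(C)C)cc(O[C@H](C)C(C)=C=O)cc2O1 | intermediate
9 | (4R,8R)-10-(dichloroalumanyloxy)-8,9-dimethyl-4-phenyl-5-(triisopropylsilyloxy)-3,4-dihydro-2H,8H-pyrano[2,3-f]chromen-2-one, the aluminium enolate (not isolated) | O=C1C[C@H](c2ccccc2)c2c(O[Si](C(C)C)(C(C)C)C(C)C)cc3O[C@H](C)C(C)=C(O[Al](Cl)Cl)c3c2O1 | intermediate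
10 | (4R,8R,9S)-8,9-dimethyl-4-phenyl-5-(triisopropylsilyloxy)-3,4,8,9-tetrahydro-2H,10H-pyrano[2,3-f]chromene-2,10-dione | O=C1C[C@H](c2ccccc2)c2c(O[Si](C(C)C)(C(C)C)C(C)C)cc3O[C@H](C)[C@H](C)C(=O)c3c2O1 | intermediate
11 | (4S)-4-benzyl-1,3-oxazolidin-2-one | O=C1N[C@@H](Cc2ccccc2)CO1 | starting material
12 | 3-methylbut-2-enoyl chloride | CC(C)=CC(=O)Cl | starting material
13 | (4S)-4-benzyl-3-(3-methylbut-2-enoyl)-1,3-oxazolidin-2-one | CC(C)=CC(=O)N1[C@@H](Cc2ccccc2)COC1=O | intermediate
14 | 1-bromo-3-methylbut-2-ene (prenyl bromide) | CC(C)=CCBr | starting material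
15 | (4S)-4-benzyl-3-[(2S)-5-methyl-2-(prop-1-en-2-yl)hex-4-enoyl]-1,3-oxazolidin-2-one | C=C(C)[C@H](CC=C(C)C)C(=O)N1[C@@H](Cc2ccccc2)COC1=O | intermediate
16 | (2S)-5-methyl-2-(prop-1-en-2-yl)hex-4-en-1-ol ((S)-lavandulol) | C=C(C)[C@H](CC=C(C)C)CO | intermediate
17 | (3S)-3-(iodomethyl)-2,6-dimethylhepta-1,5-diene ((S)-lavandulyl iodide) | C=C(C)[C@H](CC=C(C)C)CI | intermediate
18 | methyl (3R)-3-[(2R,3S)-5,7-dihydroxy-2,3-dimethyl-4-oxo-3,4-dihydro-2H-chromen-6-yl]-3-phenylpropanoate, formed as its disodium phenoxide (not isolated) | COC(=O)C[C@H](c1ccccc1)c1c(O)cc2O[C@H](C)[C@H](C)C(=O)c2c1O | intermediate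
19 | methyl (3R)-3-{(2R,3S)-5,7-dihydroxy-2,3-dimethyl-8-[(2R)-5-methyl-2-(prop-1-en-2-yl)hex-4-en-1-yl]-4-oxo-3,4-dihydro-2H-chromen-6-yl}-3-phenylpropanoate | COC(=O)C[C@H](c1ccccc1)c1c(O)c(C[C@@H](CC=C(C)C)C(C)=C)c2O[C@H](C)[C@H](C)C(=O)c2c1O | intermediate
20 | 3-methylbut-2-en-1-yl acetate (prenyl acetate) | CC(C)=CCOC(C)=O | starting material
21 | methyl (3R)-3-{(2R,3S,8S)-5-hydroxy-2,3-dimethyl-8-(3-methylbut-2-en-1-yl)-8-[(2R)-5-methyl-2-(prop-1-en-2-yl)hex-4-en-1-yl]-4,7-dioxo-3,4,7,8-tetrahydro-2H-chromen-6-yl}-3-phenylpropanoate | C=C(C)[C@H](CC=C(C)C)C[C@]1(CC=C(C)C)C(=O)C([C@H](CC(=O)OC)c2ccccc2)=C(O)C2=C1O[C@H](C)[C@H](C)C2=O | intermediate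
22 | (3R)-3-{(2R,3S,8S)-5-hydroxy-2,3-dimethyl-8-(3-methylbut-2-en-1-yl)-8-[(2R)-5-methyl-2-(prop-1-en-2-yl)hex-4-en-1-yl]-4,7-dioxo-3,4,7,8-tetrahydro-2H-chromen-6-yl}-3-phenylpropanoic acid | C=C(C)[C@H](CC=C(C)C)C[C@]1(CC=C(C)C)C(=O)C([C@H](CC(=O)O)c2ccccc2)=C(O)C2=C1O[C@H](C)[C@H](C)C2=O | target

Total step count: 12. Longest linear sequence: 8 steps (steps 1 to 5 and 10 to 12, from compound 1); the lavandulyl branch (steps 6 to 9) joins at step 10.

Steps most likely to fail

Step 5. The excited diazo ketone may lose nitrogen to a free carbene that undergoes 1,2-hydride shift instead of rearranging. The ketene may dimerise or be captured by adventitious water before the ring carbon attacks it. The cis centre next to the ketone may also epimerise by enolisation during the Lewis acid stage. The fallback sets out from 7 and comes back at 10, forming the two ring bonds in separate operations. Compound 7 is irradiated (365 nm) in dioxane/H2O so that water captures the ketene (Arndt–Eistert homologation), giving (3R)-2-methyl-3-{[(4R)-2-oxo-4-phenyl-5-(triisopropylsilyloxy)-3,4-dihydro-2H-chromen-7-yl]oxy}butanoic acid F1 as a mixture at C2. Classical intramolecular Friedel–Crafts acylation through the mixed anhydride ((CF3CO)2O, CH2Cl2, 0 °C) closes the ring, and equilibration with Et3N settles the ketone as the trans (4R,8R,9R) chromanone F2. Soft enolisation (Me3SiOTf, Et3N, CH2Cl2, 0 °C) gives the trimethylsilyl enol ether F3. Protonolysis of F3 (AcOH, THF/H2O, −20 °C) on the face anti to the C8 methyl group should return the cis ketone 10.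

Step 10. The phenoxide may be alkylated at oxygen instead of carbon, substitution at the β-branched primary iodide may be slow and lose out to elimination, and prolonged warming in base may epimerise C3. The fallback sets out from 10 and comes back at 19. The methoxide stage alone (NaOMe, MeOH, 0 °C; careful neutralisation) is used to isolate 18. N-Iodosuccinimide in CH2Cl2 at 0 °C iodinates the only free ring position to give methyl (3R)-3-[(2R,3S)-5,7-dihydroxy-8-iodo-2,3-dimethyl-4-oxo-3,4-dihydro-2H-chromen-6-yl]-3-phenylpropanoate F4. Zinc insertion into 17 (Zn dust, LiCl, THF) gives [(2S)-5-methyl-2-(prop-1-en-2-yl)hex-4-en-1-yl]zinc iodide F5. Negishi coupling of F4 with excess F5 (Pd(OAc)2, SPhos, THF, rt) then gives 19.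

Step 11. Ionisation of the prenyl acetate by zerovalent palladium may be slow, the π-prenyl complex may be captured at oxygen or at C6, and the chiral ligand may discriminate the two faces of C8 poorly. The fallback sets out from 19 and comes back at 21. It gives up catalyst control for the classical base-mediated dearomative alkylation: the disodium salt of 19 (NaOMe, MeOH, 0 °C) is treated with prenyl bromide 14. This should give 21 together with its C8 epimer, methyl (3R)-3-{(2R,3S,8R)-5-hydroxy-2,3-dimethyl-8-(3-methylbut-2-en-1-yl)-8-[(2R)-5-methyl-2-(prop-1-en-2-yl)hex-4-en-1-yl]-4,7-dioxo-3,4,7,8-tetrahydro-2H-chromen-6-yl}-3-phenylpropanoate F6. The two diastereomers are separated by preparative HPLC and 21 is carried into step 12.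

Further compounds
F1 | step 5 | (3R)-2-methyl-3-{[(4R)-2-oxo-4-phenyl-5-(triisopropylsilyloxy)-3,4-dihydro-2H-chromen-7-yl]oxy}butanoic acid (mixture at C2) | O=C1C[C@H](c2ccccc2)c2c(O[Si](C(C)C)(C(C)C)C(C)C)cc(O[C@H](C)C(C)C(=O)O)cc2O1
F2 | step 5 | (4R,8R,9R)-8,9-dimethyl-4-phenyl-5-(triisopropylsilyloxy)-3,4,8,9-tetrahydro-2H,10H-pyrano[2,3-f]chromene-2,10-dione | O=C1C[C@H](c2ccccc2)c2c(O[Si](C(C)C)(C(C)C)C(C)C)cc3O[C@H](C)[C@@H](C)C(=O)c3c2O1
F3 | step 5 | (4R,8R)-8,9-dimethyl-4-phenyl-5-(triisopropylsilyloxy)-10-(trimethylsilyloxy)-3,4-dihydro-2H,8H-pyrano[2,3-f]chromen-2-one | O=C1C[C@H](c2ccccc2)c2c(O[Si](C(C)C)(C(C)C)C(C)C)cc3O[C@H](C)C(C)=C(O[Si](C)(C)C)c3c2O1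
F4 | step 10 | methyl (3R)-3-[(2R,3S)-5,7-dihydroxy-8-iodo-2,3-dimethyl-4-oxo-3,4-dihydro-2H-chromen-6-yl]-3-phenylpropanoate | COC(=O)C[C@H](c1ccccc1)c1c(O)c(I)c2O[C@H](C)[C@H](C)C(=O)c2c1O
F5 | step 10 | [(2S)-5-methyl-2-(prop-1-en-2-yl)hex-4-en-1-yl]zinc iodide | C=C(C)[C@H](CC=C(C)C)C[Zn]I
F6 | step 11 | methyl (3R)-3-{(2R,3S,8R)-5-hydroxy-2,3-dimethyl-8-(3-methylbut-2-en-1-yl)-8-[(2R)-5-methyl-2-(prop-1-en-2-yl)hex-4-en-1-yl]-4,7-dioxo-3,4,7,8-tetrahydro-2H-chromen-6-yl}-3-phenylpropanoate | C=C(C)[C@H](CC=C(C)C)C[C@@]1(CC=C(C)C)C(=O)C([C@H](CC(=O)OC)c2ccccc2)=C(O)C2=C1O[C@H](C)[C@H](C)C2=O
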